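The plan rests on opening ring B of the tetrahydronaphthalene (naphthalene numbering; ring A aromatic, ring B = C-5 to C-8) across C-6–C-7 and C-4a–C-5. The C-5 methyl, C-5 and C-6 are then one molecule of propene lying between a primary alkyl iodide (C-7) and an aryl bromide (C-4a). The key step, a nickel-catalysed reductive radical-relay [4+2] annulation, should form both bonds and the C-5 stereocentre in one operation, exploiting the 1,4 disposition of C-7 and C-4a across C-8/C-8a and the peri strain between the C-4 oxygen and C-5. Its precursor is an acyclic aryl bromide/alkyl iodide whose C-8/C-2′ stereodiad comes from an iridium/amine allylation uniting two fragments.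

Key step: step 13

Remark (step 9): the iridium catalyst alone fixes the benzylic centre and the amine alone fixes the α-centre. The (R)-ligand antipode written below is assumed to be the one that sets 3S; if the sense is the opposite, its antipode would be used.

Remark (step 5): the bromination is assumed to follow the isovanillin pattern, i.e. ortho to the C-3 hydroxyl between OH and CHO.

Step 1
Reactants: 1 (R)-3-bromo-2-methylpropan-1-ol
Product: 2 (R)-benzyl 3-bromo-2-methylpropyl ether
Conditions: benzyl 2,2,2-trichloroacetimidate, TfOH (cat.), CH2Cl2–cyclohexane, 0 °C to rt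
Reagents that add atoms: benzyl 2,2,2-trichloroacetimidate, N=C(OCc1ccccc1)C(Cl)(Cl)Cl
Why: Acid-catalysed trichloroacetimidate O-benzylation avoids base, so the bromo alcohol cannot close to an oxetane and the chiral-pool stereocentre is untouched.

Step 2
Reactants: 2 (R)-benzyl 3-bromo-2-methylpropyl ether; 3 pent-4-enylmagnesium bromide
Product: 4 (S)-benzyl 2-methyloct-7-enyl ether
Conditions: Li2CuCl4 (3 mol %), THF, −10 to 0 °C
Reagents that add atoms: none
Why: Copper-catalysed sp3–sp3 cross-coupling of a Grignard reagent with a primary alkyl bromide tolerates the β-branch and does not involve the stereocentre (the descriptor changes to S only by priority).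

Step 3
Reactants: 4 (S)-benzyl 2-methyloct-7-enyl ether
Product: 5 (S)-7-(benzyloxy)-6-methylheptanal
Conditions: O3, CH2Cl2, −78 °C; then PPh3, −78 °C to rt
Reagents that add atoms: ozone, O=[O+][O-]
Why: Ozonolysis with reductive work-up cleaves the only alkene to the aldehyde, and the benzyl ether should survive at −78 °C.

Step 4
Reactants: 6 5-iodovanillin (4-hydroxy-3-iodo-5-methoxybenzaldehyde)
Product: 7 3,4-dihydroxy-5-iodobenzaldehyde
Conditions: AlCl3, pyridine, CH2Cl2, reflux; then aq. HCl
Reagents that add atoms: none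
Why: Lewis acid/pyridine demethylation of an ortho-hydroxy aryl methyl ether is chelation-assisted and should leave the aryl iodide and the aldehyde intact.

Step 5
Reactants: 7 3,4-dihydroxy-5-iodobenzaldehyde
Product: 8 2-bromo-3,4-dihydroxy-5-iodobenzaldehyde
Conditions: Br2 (1.05 equiv), NaOAc, Fe powder (cat.), AcOH, rt
Reagents that add atoms: bromine, BrBr
Why: Electrophilic aromatic bromination is directed ortho to the C-3 hydroxyl into the position between OH and CHO, as with isovanillin, because the para position is flanked by the formyl group and the large iodine.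

Step 6
Reactants: 8 2-bromo-3,4-dihydroxy-5-iodobenzaldehyde
Product: 9 3,4-bis(benzyloxy)-2-bromo-5-iodobenzaldehyde
Conditions: BnBr (2.3 equiv), K2CO3, DMF, rt to 50 °C
Reagents that add atoms: benzyl bromide, BrCc1ccccc1
Why: Williamson etherification of both phenols gives hydrogenolysable protection for the catechol.

Step 7
Reactants: 9 3,4-bis(benzyloxy)-2-bromo-5-iodobenzaldehyde
Product: 10 benzyl 2,3-bis(benzyloxy)-4-bromo-5-formylbenzoate
Conditions: Pd(OAc)2 (5 mol %), Xantphos (6 mol %), CO (1 atm), BnOH (3 equiv), Et3N, toluene, 70 °C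
Reagents that add atoms: carbon monoxide, [C-]#[O+]; benzyl alcohol, OCc1ccccc1
Why: In this palladium-catalysed alkoxycarbonylation, oxidative addition to the C–I bond is much faster than to the doubly ortho-substituted C–Br bond, so only the iodide should become the benzyl ester.

Step 8
Reactants: 10 benzyl 2,3-bis(benzyloxy)-4-bromo-5-formylbenzoate
Product: 11 benzyl 2,3-bis(benzyloxy)-4-bromo-5-(1-hydroxyprop-2-enyl)benzoate (racemic)
Conditions: vinylmagnesium bromide (1.1 equiv), THF, −78 °C; then H2O
Reagents that add atoms: vinylmagnesium bromide, C=C[Mg]Br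
Why: Grignard 1,2-addition to the aldehyde at −78 °C is far faster than attack on the hindered benzyl ester or halogen–metal exchange, and the racemic carbinol is exactly what the enantioconvergent next step needs.

Step 9
Reactants: 11 benzyl 2,3-bis(benzyloxy)-4-bromo-5-(1-hydroxyprop-2-enyl)benzoate (racemic); 5 (S)-7-(benzyloxy)-6-methylheptanal
Product: 13 benzyl 2,3-bis(benzyloxy)-5-[(3S,4S,8S)-9-(benzyloxy)-4-(hydroxymethyl)-8-methylnon-1-en-3-yl]-4-bromobenzoate, via pentenal 12 (not isolated)
Conditions: [Ir(cod)Cl]2 (3 mol %), (R)-BINOL-derived N-dibenzo[b,f]azepinyl phosphoramidite–olefin ligand (12 mol %), (R)-2-{bis[3,5-bis(trifluoromethyl)phenyl](trimethylsilyloxy)methyl}pyrrolidine (15 mol %), (MeO)2P(O)OH (50 mol %), 5 (2.5 equiv), ClCH2CH2Cl, 25 °C; then NaBH4, MeOH, 0 °C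
Reagents that add atoms: none
Why: In this stereodivergent dual catalysis (iridium-catalysed asymmetric allylic alkylation combined with enamine catalysis) the iridium–phosphoramidite–olefin catalyst ionises racemic 11 to one π-allyl complex and sets the benzylic centre (3S) with branched regiochemistry, the enamine of 5 with the (R)-diarylprolinol silyl ether independently sets the α-centre (4S), and the aldehyde is reduced in the same flask before it can epimerise.

Step 10
Reactants: 13 benzyl 2,3-bis(benzyloxy)-5-[(3S,4S,8S)-9-(benzyloxy)-4-(hydroxymethyl)-8-methylnon-1-en-3-yl]-4-bromobenzoate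
Product: 14 benzyl 5-[(3S,4S,8S)-4-(acetoxymethyl)-9-(benzyloxy)-8-methylnon-1-en-3-yl]-2,3-bis(benzyloxy)-4-bromobenzoate
Conditions: Ac2O, pyridine, DMAP (cat.), CH2Cl2, 0 °C to rt
Reagents that add atoms: acetic anhydride, CC(=O)OC(C)=O
Why: Standard acylation of the primary alcohol installs the acetate of the target early, because every later step tolerates it.

Step 11
Reactants: 14 benzyl 5-[(3S,4S,8S)-4-(acetoxymethyl)-9-(benzyloxy)-8-methylnon-1-en-3-yl]-2,3-bis(benzyloxy)-4-bromobenzoate
Product: 16 benzyl 5-[(2S,3S,7S)-3-(acetoxymethyl)-8-(benzyloxy)-1-hydroxy-7-methyloctan-2-yl]-2,3-bis(benzyloxy)-4-bromobenzoate, via aldehyde 15 (not isolated)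
Conditions: O3, CH2Cl2–MeOH, −78 °C; then NaBH4, −78 to 0 °C
Reagents that add atoms: ozone, O=[O+][O-]
Why: Ozonolysis of the vinyl group with borohydride work-up excises the terminal carbon and reduces the epimerisable α-aryl aldehyde at once, which should give the future C-7 carbinol without loss of configuration at the benzylic centre.

Step 12
Reactants: 16 benzyl 5-[(2S,3S,7S)-3-(acetoxymethyl)-8-(benzyloxy)-1-hydroxy-7-methyloctan-2-yl]-2,3-bis(benzyloxy)-4-bromobenzoate
Product: 17 benzyl 5-[(2S,3S,7S)-3-(acetoxymethyl)-8-(benzyloxy)-1-iodo-7-methyloctan-2-yl]-2,3-bis(benzyloxy)-4-bromobenzoate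
Conditions: I2, PPh3, imidazole, CH2Cl2, 0 °C to rt
Reagents that add atoms: iodine, II
Why: Appel-type iodination converts the primary alcohol into the iodide by SN2 at a non-stereogenic carbon.

Step 13
Reactants: 17 benzyl 5-[(2S,3S,7S)-3-(acetoxymethyl)-8-(benzyloxy)-1-iodo-7-methyloctan-2-yl]-2,3-bis(benzyloxy)-4-bromobenzoate; 18 propene
Product: 19 benzyl (5R,8S)-8-[(2S,6S)-1-acetoxy-7-(benzyloxy)-6-methylheptan-2-yl]-3,4-bis(benzyloxy)-5-methyl-5,6,7,8-tetrahydronaphthalene-2-carboxylate
Conditions: NiBr2·DME (10 mol %), 4,4′-di-tert-butyl-2,2′-bipyridine (12 mol %), Mn powder (3 equiv), propene (condensed, ca. 30 equiv, sealed tube), DMA, 25 °C, slow addition of 17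
Reagents that add atoms: none
Why: Proposed new method: low-valent (monovalent) nickel abstracts iodine from 17 to give the primary C-7 radical, which adds to the unsubstituted terminus of propene (new C-6–C-7 bond) and leaves a secondary radical at the methyl-bearing carbon; this radical is captured by the aryl–nickel bromide (divalent nickel) formed by oxidative addition of the C–Br bond of the same molecule, and reductive elimination from the resulting trivalent aryl(alkyl)nickel forms the C-4a–C-5 bond. The closest known reaction type is the nickel-catalysed reductive 1,2-alkylarylation (three-component dicarbofunctionalisation) of alkenes with alkyl iodides and aryl halides, here with both electrophiles in one molecule so that it becomes an annulation. Ring B is closed by C(sp2)–C(sp3) reductive elimination from a seven-membered nickelacycle, i.e. a six-membered ring made by an intermolecular radical addition followed by an intramolecular cross-coupling (formal [4+2]). The new C-5 stereocentre is under substrate control: capture of the radical at nickel is expected to be reversible, and the nickelacycle that places the C-5 methyl pseudoaxial, away from the peri benzyloxy group at C-4, with the C-8 side chain pseudoaxial away from H-1, should eliminate faster, giving the 5,8-trans (5R) isomer. The step needs regioselectivity (alkyl to CH2, aryl to CH of propene), secured by the preference of alkyl radicals for the terminal carbon and by delivery of the aryl group only through nickel. It also needs intermolecular addition to outrun direct alkyl–aryl coupling, secured by the large excess of propene, the slow addition and the strain of the benzocyclobutene that direct coupling would have to form.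

Step 14
Reactants: 19 benzyl (5R,8S)-8-[(2S,6S)-1-acetoxy-7-(benzyloxy)-6-methylheptan-2-yl]-3,4-bis(benzyloxy)-5-methyl-5,6,7,8-tetrahydronaphthalene-2-carboxylate
Product: 20 (5R,8S)-8-[(2S,6S)-1-acetoxy-7-hydroxy-6-methylheptan-2-yl]-3,4-dihydroxy-5-methyl-5,6,7,8-tetrahydronaphthalene-2-carboxylic acid (target)
Conditions: H2 (1 atm), Pd/C (10 wt %), EtOAc–EtOH, rt
Reagents that add atoms: none
Why: Hydrogenolysis should remove the three benzyl ethers and the benzyl ester in one step while the acetate, the free primary alcohol and all four stereocentres are inert.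

Compound list
1 | (R)-3-bromo-2-methylpropan-1-ol | BrC[C@H](C)CO | starting material
2 | (R)-benzyl 3-bromo-2-methylpropyl ether | BrC[C@H](C)COCc1ccccc1 | intermediate
3 | pent-4-enylmagnesium bromide | C=CCCC[Mg]Br | starting material
4 | (S)-benzyl 2-methyloct-7-enyl ether | C=CCCCC[C@H](C)COCc1ccccc1 | intermediate
5 | (S)-7-(benzyloxy)-6-methylheptanal | O=CCCCC[C@H](C)COCc1ccccc1 | intermediate
6 | 5-iodovanillin (4-hydroxy-3-iodo-5-methoxybenzaldehyde) | COc1cc(C=O)cc(I)c1O | starting material
7 | 3,4-dihydroxy-5-iodobenzaldehyde | O=Cc1cc(O)c(O)c(I)c1 | intermediate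
8 | 2-bromo-3,4-dihydroxy-5-iodobenzaldehyde | O=Cc1cc(I)c(O)c(O)c1Br | intermediate
9 | 3,4-bis(benzyloxy)-2-bromo-5-iodobenzaldehyde | O=Cc1cc(I)c(OCc2ccccc2)c(OCc2ccccc2)c1Br | intermediate
10 | benzyl 2,3-bis(benzyloxy)-4-bromo-5-formylbenzoate | O=Cc1cc(C(=O)OCc2ccccc2)c(OCc2ccccc2)c(OCc2ccccc2)c1Br | intermediate
11 | benzyl 2,3-bis(benzyloxy)-4-bromo-5-(1-hydroxyprop-2-enyl)benzoate (racemic) | C=CC(O)c1cc(C(=O)OCc2ccccc2)c(OCc2ccccc2)c(OCc2ccccc2)c1Br | intermediate
12 | benzyl 2,3-bis(benzyloxy)-5-[(3S,4S,8S)-9-(benzyloxy)-4-formyl-8-methylnon-1-en-3-yl]-4-bromobenzoate (not isolated) | O=C[C@@H](CCC[C@H](C)COCc1ccccc1)[C@@H](c1cc(C(=O)OCc2ccccc2)c(OCc2ccccc2)c(OCc2ccccc2)c1Br)C=C | intermediate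
13 | benzyl 2,3-bis(benzyloxy)-5-[(3S,4S,8S)-9-(benzyloxy)-4-(hydroxymethyl)-8-methylnon-1-en-3-yl]-4-bromobenzoate | OC[C@@H](CCC[C@H](C)COCc1ccccc1)[C@@H](c1cc(C(=O)OCc2ccccc2)c(OCc2ccccc2)c(OCc2ccccc2)c1Br)C=C | intermediate
14 | benzyl 5-[(3S,4S,8S)-4-(acetoxymethyl)-9-(benzyloxy)-8-methylnon-1-en-3-yl]-2,3-bis(benzyloxy)-4-bromobenzoate | CC(=O)OC[C@@H](CCC[C@H](C)COCc1ccccc1)[C@@H](c1cc(C(=O)OCc2ccccc2)c(OCc2ccccc2)c(OCc2ccccc2)c1Br)C=C | intermediate
15 | benzyl 5-[(2S,3S,7S)-3-(acetoxymethyl)-8-(benzyloxy)-7-methyl-1-oxooctan-2-yl]-2,3-bis(benzyloxy)-4-bromobenzoate (not isolated) | CC(=O)OC[C@@H](CCC[C@H](C)COCc1ccccc1)[C@@H](c1cc(C(=O)OCc2ccccc2)c(OCc2ccccc2)c(OCc2ccccc2)c1Br)C=O | intermediate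
16 | benzyl 5-[(2S,3S,7S)-3-(acetoxymethyl)-8-(benzyloxy)-1-hydroxy-7-methyloctan-2-yl]-2,3-bis(benzyloxy)-4-bromobenzoate | CC(=O)OC[C@@H](CCC[C@H](C)COCc1ccccc1)[C@@H](c1cc(C(=O)OCc2ccccc2)c(OCc2ccccc2)c(OCc2ccccc2)c1Br)CO | intermediate
17 | benzyl 5-[(2S,3S,7S)-3-(acetoxymethyl)-8-(benzyloxy)-1-iodo-7-methyloctan-2-yl]-2,3-bis(benzyloxy)-4-bromobenzoate | CC(=O)OC[C@@H](CCC[C@H](C)COCc1ccccc1)[C@@H](c1cc(C(=O)OCc2ccccc2)c(OCc2ccccc2)c(OCc2ccccc2)c1Br)CI | intermediate
18 | propene | C=CC | starting material
19 | benzyl (5R,8S)-8-[(2S,6S)-1-acetoxy-7-(benzyloxy)-6-methylheptan-2-yl]-3,4-bis(benzyloxy)-5-methyl-5,6,7,8-tetrahydronaphthalene-2-carboxylate | CC(=O)OC[C@@H](CCC[C@H](C)COCc1ccccc1)[C@@H]1CC[C@@H](C)c2c1cc(C(=O)OCc3ccccc3)c(OCc3ccccc3)c2OCc1ccccc1 | intermediate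
20 | (5R,8S)-8-[(2S,6S)-1-acetoxy-7-hydroxy-6-methylheptan-2-yl]-3,4-dihydroxy-5-methyl-5,6,7,8-tetrahydronaphthalene-2-carboxylic acid | CC(=O)OC[C@@H](CCC[C@H](C)CO)[C@@H]1CC[C@@H](C)c2c1cc(C(=O)O)c(O)c2O | target

Total step count: 14. Longest linear sequence: 11 steps (steps 4 to 14, from 6 to 20).

Steps most likely to fail

Step 13 (key step). Addition of the unstabilised primary radical to an unactivated alkene may be too slow relative to its capture by nickel, which would lead to hydrodehalogenation, β-hydride elimination to the styrene or chain walking. The doubly ortho-substituted aryl–nickel may also couple sluggishly, and facial control in the ring closure may be poor. Fallback with known chemistry, setting out from 17 and returning at 19: radical allylation of the iodide with allyltributylstannane and AIBN (PhH, 80 °C; the alkyl iodide is abstracted far faster than the aryl bromide) should give benzyl 5-[(5S,6S,10S)-6-(acetoxymethyl)-11-(benzyloxy)-10-methylundec-1-en-5-yl]-2,3-bis(benzyloxy)-4-bromobenzoate F1. Slow addition of Bu3SnH with AIBN (PhH, 80 °C) should then generate the aryl radical, which closes ring B by 6-exo-trig cyclisation onto the terminal alkene, and the exocyclic primary radical is reduced to the C-5 methyl, giving 19. The same peri-strain argument is expected to favour the 5,8-trans isomer; any cis isomer would be removed by chromatography.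

Step 9. The ortho-bromo substituent may slow ionisation of the carbinol to the allyl–iridium species and erode the selectivity at either centre, and the α-branched aldehyde may epimerise before reduction. Fallback by auxiliary control, setting out from 10 and returning at 13: Horner–Wadsworth–Emmons olefination of 10 with diethyl {2-oxo-2-[(4S)-2-oxo-4-phenyloxazolidin-3-yl]ethyl}phosphonate (LiCl, iPr2NEt, MeCN) should give benzyl 2,3-bis(benzyloxy)-4-bromo-5-{(E)-3-oxo-3-[(4S)-2-oxo-4-phenyloxazolidin-3-yl]prop-1-enyl}benzoate F2. Conjugate addition of vinylmagnesium bromide/CuBr·SMe2 (THF, −40 °C) to the chelated s-cis enoyl imide, anti to the phenyl group, should give benzyl 2,3-bis(benzyloxy)-4-bromo-5-{(3R)-5-oxo-5-[(4S)-2-oxo-4-phenyloxazolidin-3-yl]pent-1-en-3-yl}benzoate F3, with the benzylic centre in the required sense. The alkylating agent comes from 2: copper-catalysed coupling with allylmagnesium bromide (Li2CuCl4, THF) gives (S)-benzyl 2-methylhex-5-enyl ether F4, ozonolysis with NaBH4 work-up gives (S)-5-(benzyloxy)-4-methylpentan-1-ol F5, and Tf2O/2,6-lutidine gives (S)-5-(benzyloxy)-4-methylpentyl trifluoromethanesulfonate F6. Alkylation of the sodium Z-enolate of F3 (NaHMDS, THF, −78 °C) with F6, again anti to the phenyl group, should give benzyl 2,3-bis(benzyloxy)-5-{(3S,4S,8S)-9-(benzyloxy)-8-methyl-4-[(4S)-2-oxo-4-phenyloxazolidine-3-carbonyl]non-1-en-3-yl}-4-bromobenzoate F7. Reductive removal of the auxiliary (LiBH4, MeOH, Et2O, 0 °C; the hindered benzyl ester reacts more slowly) returns 13.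

Step 5. Bromination may go para instead of ortho to the C-3 hydroxyl, may displace iodine by ipso attack, or may oxidise the free catechol. Fallback that enforces the isovanillin substitution pattern before bromination, setting out from 7 and returning at 9: selective benzylation of the more acidic 4-hydroxyl (BnBr 1.0 equiv, NaHCO3, DMF, 40 °C) should give 4-(benzyloxy)-3-hydroxy-5-iodobenzaldehyde F8. Bromination (Br2, NaOAc, Fe powder, AcOH) ortho to the single free hydroxyl should then give 4-(benzyloxy)-2-bromo-3-hydroxy-5-iodobenzaldehyde F9. Benzylation of the remaining phenol (BnBr, K2CO3, DMF) gives 9.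

Further compounds
F1 | step 13 | benzyl 5-[(5S,6S,10S)-6-(acetoxymethyl)-11-(benzyloxy)-10-methylundec-1-en-5-yl]-2,3-bis(benzyloxy)-4-bromobenzoate | CC(=O)OC[C@@H](CCC[C@H](C)COCc1ccccc1)[C@@H](c1cc(C(=O)OCc2ccccc2)c(OCc2ccccc2)c(OCc2ccccc2)c1Br)CCC=C
F2 | step 9 | benzyl 2,3-bis(benzyloxy)-4-bromo-5-{(E)-3-oxo-3-[(4S)-2-oxo-4-phenyloxazolidin-3-yl]prop-1-enyl}benzoate | O=C(/C=C/c1cc(C(=O)OCc2ccccc2)c(OCc2ccccc2)c(OCc2ccccc2)c1Br)N1C(=O)OC[C@@H]1c1ccccc1
F3 | step 9 | benzyl 2,3-bis(benzyloxy)-4-bromo-5-{(3R)-5-oxo-5-[(4S)-2-oxo-4-phenyloxazolidin-3-yl]pent-1-en-3-yl}benzoate | O=C(C[C@@H](c1cc(C(=O)OCc2ccccc2)c(OCc2ccccc2)c(OCc2ccccc2)c1Br)C=C)N1C(=O)OC[C@@H]1c1ccccc1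
F4 | step 9 | (S)-benzyl 2-methylhex-5-enyl ether | C=CCC[C@H](C)COCc1ccccc1
F5 | step 9 | (S)-5-(benzyloxy)-4-methylpentan-1-ol | OCCC[C@H](C)COCc1ccccc1
F6 | step 9 | (S)-5-(benzyloxy)-4-methylpentyl trifluoromethanesulfonate | O=S(=O)(OCCC[C@H](C)COCc1ccccc1)C(F)(F)F
F7 | step 9 | benzyl 2,3-bis(benzyloxy)-5-{(3S,4S,8S)-9-(benzyloxy)-8-methyl-4-[(4S)-2-oxo-4-phenyloxazolidine-3-carbonyl]non-1-en-3-yl}-4-bromobenzoate | O=C([C@@H](CCC[C@H](C)COCc1ccccc1)[C@@H](c1cc(C(=O)OCc2ccccc2)c(OCc2ccccc2)c(OCc2ccccc2)c1Br)C=C)N1C(=O)OC[C@@H]1c1ccccc1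
F8 | step 5 | 4-(benzyloxy)-3-hydroxy-5-iodobenzaldehyde | O=Cc1cc(O)c(OCc2ccccc2)c(I)c1
F9 | step 5 | 4-(benzyloxy)-2-bromo-3-hydroxy-5-iodobenzaldehyde | O=Cc1cc(I)c(OCc2ccccc2)c(O)c1Br
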